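**Assumption:** the target has no stereocentre and no stereogenic double bond, so "single enantiomer" means the one achiral compound; stereocentres that appear on the way are racemic and are erased again.

**Retrosynthetic overview**
1. Target ⇐ tris(benzyl ether) stilbene by one hydrogenation (C=C saturation plus three O-debenzylations); stilbene ⇐ carbinol ⇐ aryl ketone ⇐ β-keto ester by decarboxylation.
2. Key C–C bond (the two future bridge carbons): crossed Claisen condensation of the enolate of the fully substituted ring A arylacetate with methyl 3-methoxybenzoate.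
3. Ring A arylacetate ⇐ double Negishi benzylation of a 2,6-dibromide with a 4-(benzyloxy)benzylzinc reagent ⇐ NBS dibromination.
4. Oxygen differentiation on ring A: thiolate mono-demethylation of 3,5-dimethoxyphenylacetic acid, then methyl ester and benzyl ether.
5. No ring is built: all four benzene rings come from commercial aromatics (ring A from the arylacetic acid, ring B from the benzoate, the two outer rings from 4-(benzyloxy)benzyl chloride).

**Route**

Step 1
Reactants: 1 2-(3,5-dimethoxyphenyl)acetic acid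
Product: 3 2-(3-hydroxy-5-methoxyphenyl)acetic acid, via disodium phenoxide carboxylate 2 (not isolated)
Conditions: NaSEt (3.5 equiv), DMF, 150 °C, 3 h; then 2 M HCl
Reagents that add atoms: none
Why: Thiolate SN2 O-demethylation stops after one methyl group because the ring then carries an aryloxide that strongly disfavours a second cleavage, so the symmetric diether is desymmetrised.

Step 2
Reactants: 3 2-(3-hydroxy-5-methoxyphenyl)acetic acid
Product: 4 methyl 2-(3-hydroxy-5-methoxyphenyl)acetate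
Conditions: MeOH, H2SO4 (cat.), reflux
Reagents that add atoms: methanol, CO
Why: Fischer esterification of an unhindered arylacetic acid in excess methanol leaves the phenol untouched.

Step 3
Reactants: 4 methyl 2-(3-hydroxy-5-methoxyphenyl)acetate
Product: 5 methyl 2-[3-(benzyloxy)-5-methoxyphenyl]acetate
Conditions: BnBr (1.1 equiv), K2CO3 (1.5 equiv), acetone, reflux
Reagents that add atoms: benzyl bromide, BrCc1ccccc1
Why: Williamson ether synthesis, in which K2CO3 deprotonates only the phenol and not the ester α-position.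

Step 4
Reactants: 5 methyl 2-[3-(benzyloxy)-5-methoxyphenyl]acetate
Product: 8 methyl 2-[3-(benzyloxy)-2,6-dibromo-5-methoxyphenyl]acetate, via 2-bromo-3-benzyloxy monobromide 6 (not isolated), via 2-bromo-5-benzyloxy monobromide 7 (not isolated)
Conditions: NBS (2.1 equiv), MeCN, 0 °C → rt, dark
Reagents that add atoms: N-bromosuccinimide, O=C1CCC(=O)N1Br
Why: Electrophilic aromatic bromination goes para to one alkoxy group and ortho to the other, at the two positions flanking the CH2CO2Me group, while the position between the two alkoxy groups is the slowest, as in the known 2,6-dihalogenation of 3,5-dialkoxytoluenes and benzoates.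

Step 5
Reactants: 9 4-(benzyloxy)benzyl chloride
Product: 10 [4-(benzyloxy)benzyl]zinc chloride
Conditions: Zn dust (1.5 equiv, activated with BrCH2CH2Br and Me3SiCl), LiCl (1.5 equiv), THF, 25 °C; used as a titrated THF solution
Reagents that add atoms: zinc, [Zn]
Why: LiCl-promoted direct zinc insertion into a benzylic chloride gives a benzylic zinc reagent that is stable in THF and tolerates ethers and esters.

Step 6
Reactants: 8 methyl 2-[3-(benzyloxy)-2,6-dibromo-5-methoxyphenyl]acetate; 10 [4-(benzyloxy)benzyl]zinc chloride (3.0 equiv)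
Product: 13 methyl 2-{3-(benzyloxy)-2,6-bis[4-(benzyloxy)benzyl]-5-methoxyphenyl}acetate, via 6-bromo mono-benzylated ester 11 (not isolated), via 2-bromo mono-benzylated ester 12 (not isolated)
Conditions: Pd(OAc)2 (5 mol %), SPhos (2-dicyclohexylphosphino-2′,6′-dimethoxybiphenyl, 10 mol %), THF, 25 → 60 °C
Reagents that add atoms: none
Why: Double Negishi sp2–sp3 cross-coupling, in which SPhos-ligated zerovalent palladium inserts into hindered electron-rich aryl bromides and the benzylzinc partner has no β-hydrogen and does not attack the ester.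

Step 7
Reactants: 13 methyl 2-{3-(benzyloxy)-2,6-bis[4-(benzyloxy)benzyl]-5-methoxyphenyl}acetate; 14 methyl 3-methoxybenzoate (1.3 equiv)
Product: 17 methyl 2-{3-(benzyloxy)-2,6-bis[4-(benzyloxy)benzyl]-5-methoxyphenyl}-3-(3-methoxyphenyl)-3-oxopropanoate (racemic), via lithium ester enolate 15 (not isolated), via lithium keto ester enolate 16 (not isolated)
Conditions: LiN(SiMe3)2 (2.5 equiv), THF, −78 °C, then 14, −78 °C → rt; quench with cold 1 M HCl
Reagents that add atoms: none
Why: Crossed Claisen condensation in which only the arylacetate can enolise, the benzoate is an unhindered non-enolisable acceptor, and deprotonation of the product by the second equivalent of base drives the reaction; the new stereocentre is racemic and is removed in step 8.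

Step 8
Reactants: 17 methyl 2-{3-(benzyloxy)-2,6-bis[4-(benzyloxy)benzyl]-5-methoxyphenyl}-3-(3-methoxyphenyl)-3-oxopropanoate
Product: 19 2-{3-(benzyloxy)-2,6-bis[4-(benzyloxy)benzyl]-5-methoxyphenyl}-1-(3-methoxyphenyl)ethan-1-one, via lithium keto carboxylate 18 (not isolated)
Conditions: LiCl (3 equiv), H2O (3 equiv), DMSO, 140 °C
Reagents that add atoms: none
Why: Krapcho dealkoxycarbonylation (chloride SN2 at the ester methyl, then loss of CO2 from the β-keto carboxylate) avoids hydroxide and therefore retro-Claisen cleavage, and aryl benzyl ethers survive it.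

Step 9
Reactants: 19 2-{3-(benzyloxy)-2,6-bis[4-(benzyloxy)benzyl]-5-methoxyphenyl}-1-(3-methoxyphenyl)ethan-1-one
Product: 20 2-{3-(benzyloxy)-2,6-bis[4-(benzyloxy)benzyl]-5-methoxyphenyl}-1-(3-methoxyphenyl)ethan-1-ol (racemic)
Conditions: NaBH4 (1.5 equiv), THF/MeOH (1:1), 0 °C → rt
Reagents that add atoms: none
Why: Hydride reduction of an unhindered aryl ketone gives the racemic benzylic alcohol, whose stereocentre disappears in step 10.

Step 10
Reactants: 20 2-{3-(benzyloxy)-2,6-bis[4-(benzyloxy)benzyl]-5-methoxyphenyl}-1-(3-methoxyphenyl)ethan-1-ol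
Product: 21 1-(benzyloxy)-2,4-bis[4-(benzyloxy)benzyl]-5-methoxy-3-[(E)-2-(3-methoxyphenyl)ethenyl]benzene
Conditions: TsOH·H2O (10 mol %), toluene, reflux, Dean–Stark, 1–2 h
Reagents that add atoms: none
Why: Acid-catalysed E1 dehydration of a 1,2-diarylethanol can only give the conjugated stilbene, with the E isomer favoured thermodynamically and the geometry irrelevant after step 11.

Step 11
Reactants: 21 1-(benzyloxy)-2,4-bis[4-(benzyloxy)benzyl]-5-methoxy-3-[(E)-2-(3-methoxyphenyl)ethenyl]benzene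
Product: 23 2,4-bis(4-hydroxybenzyl)-5-methoxy-3-[2-(3-methoxyphenyl)ethyl]phenol, via saturated tribenzyl ether 22 (not isolated)
Conditions: H2 (1–3 atm), 10% Pd/C, EtOAc/MeOH (1:1), rt
Reagents that add atoms: none
Why: Heterogeneous catalytic hydrogenation saturates the stilbene and hydrogenolyses the three aryl benzyl ethers, while methyl ethers and diarylmethane C–C bonds are inert and the product has no stereocentre.

**Compound list**
1 | 2-(3,5-dimethoxyphenyl)acetic acid | COc1cc(CC(=O)O)cc(OC)c1 | starting material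
2 | disodium 2-(3-methoxy-5-oxidophenyl)acetate | COc1cc([O-])cc(CC(=O)[O-])c1.[Na+].[Na+] | intermediate
3 | 2-(3-hydroxy-5-methoxyphenyl)acetic acid | COc1cc(O)cc(CC(=O)O)c1 | intermediate
4 | methyl 2-(3-hydroxy-5-methoxyphenyl)acetate | COC(=O)Cc1cc(O)cc(OC)c1 | intermediate
5 | methyl 2-[3-(benzyloxy)-5-methoxyphenyl]acetate | COC(=O)Cc1cc(OC)cc(OCc2ccccc2)c1 | intermediate
6 | methyl 2-[3-(benzyloxy)-2-bromo-5-methoxyphenyl]acetate | COC(=O)Cc1cc(OC)cc(OCc2ccccc2)c1Br | intermediate
7 | methyl 2-[5-(benzyloxy)-2-bromo-3-methoxyphenyl]acetate | COC(=O)Cc1cc(OCc2ccccc2)cc(OC)c1Br | intermediate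
8 | methyl 2-[3-(benzyloxy)-2,6-dibromo-5-methoxyphenyl]acetate | COC(=O)Cc1c(Br)c(OC)cc(OCc2ccccc2)c1Br | intermediate
9 | 4-(benzyloxy)benzyl chloride | ClCc1ccc(OCc2ccccc2)cc1 | starting material
10 | [4-(benzyloxy)benzyl]zinc chloride (THF solution containing LiCl) | Cl[Zn]Cc1ccc(OCc2ccccc2)cc1 | intermediate
11 | methyl 2-{3-(benzyloxy)-2-[4-(benzyloxy)benzyl]-6-bromo-5-methoxyphenyl}acetate | COC(=O)Cc1c(Br)c(OC)cc(OCc2ccccc2)c1Cc1ccc(OCc2ccccc2)cc1 | intermediate
12 | methyl 2-{3-(benzyloxy)-6-[4-(benzyloxy)benzyl]-2-bromo-5-methoxyphenyl}acetate | COC(=O)Cc1c(Cc2ccc(OCc3ccccc3)cc2)c(OC)cc(OCc2ccccc2)c1Br | intermediate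
13 | methyl 2-{3-(benzyloxy)-2,6-bis[4-(benzyloxy)benzyl]-5-methoxyphenyl}acetate | COC(=O)Cc1c(Cc2ccc(OCc3ccccc3)cc2)c(OC)cc(OCc2ccccc2)c1Cc1ccc(OCc2ccccc2)cc1 | intermediate
14 | methyl 3-methoxybenzoate | COC(=O)c1cccc(OC)c1 | starting material
15 | lithium enolate of ester 13 (lithium 1-methoxy-2-arylethen-1-olate) | [Li+].COC([O-])=Cc1c(Cc2ccc(OCc3ccccc3)cc2)c(OC)cc(OCc2ccccc2)c1Cc1ccc(OCc2ccccc2)cc1 | intermediate
16 | lithium enolate of β-keto ester 17 | [Li+].COC(=O)C(=C([O-])c1cccc(OC)c1)c1c(Cc2ccc(OCc3ccccc3)cc2)c(OC)cc(OCc2ccccc2)c1Cc1ccc(OCc2ccccc2)cc1 | intermediate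
17 | methyl 2-{3-(benzyloxy)-2,6-bis[4-(benzyloxy)benzyl]-5-methoxyphenyl}-3-(3-methoxyphenyl)-3-oxopropanoate (racemic) | COC(=O)C(C(=O)c1cccc(OC)c1)c1c(Cc2ccc(OCc3ccccc3)cc2)c(OC)cc(OCc2ccccc2)c1Cc1ccc(OCc2ccccc2)cc1 | intermediate
18 | lithium 2-{3-(benzyloxy)-2,6-bis[4-(benzyloxy)benzyl]-5-methoxyphenyl}-3-(3-methoxyphenyl)-3-oxopropanoate | [Li+].[O-]C(=O)C(C(=O)c1cccc(OC)c1)c1c(Cc2ccc(OCc3ccccc3)cc2)c(OC)cc(OCc2ccccc2)c1Cc1ccc(OCc2ccccc2)cc1 | intermediate
19 | 2-{3-(benzyloxy)-2,6-bis[4-(benzyloxy)benzyl]-5-methoxyphenyl}-1-(3-methoxyphenyl)ethan-1-one | COc1cccc(C(=O)Cc2c(Cc3ccc(OCc4ccccc4)cc3)c(OCc3ccccc3)cc(OC)c2Cc2ccc(OCc3ccccc3)cc2)c1 | intermediate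
20 | 2-{3-(benzyloxy)-2,6-bis[4-(benzyloxy)benzyl]-5-methoxyphenyl}-1-(3-methoxyphenyl)ethan-1-ol (racemic) | COc1cccc(C(O)Cc2c(Cc3ccc(OCc4ccccc4)cc3)c(OCc3ccccc3)cc(OC)c2Cc2ccc(OCc3ccccc3)cc2)c1 | intermediate
21 | 1-(benzyloxy)-2,4-bis[4-(benzyloxy)benzyl]-5-methoxy-3-[(E)-2-(3-methoxyphenyl)ethenyl]benzene | COc1cccc(/C=C/c2c(Cc3ccc(OCc4ccccc4)cc3)c(OCc3ccccc3)cc(OC)c2Cc2ccc(OCc3ccccc3)cc2)c1 | intermediate
22 | 1-(benzyloxy)-2,4-bis[4-(benzyloxy)benzyl]-5-methoxy-3-[2-(3-methoxyphenyl)ethyl]benzene | COc1cccc(CCc2c(Cc3ccc(OCc4ccccc4)cc3)c(OCc3ccccc3)cc(OC)c2Cc2ccc(OCc3ccccc3)cc2)c1 | intermediate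
23 | 2,4-bis(4-hydroxybenzyl)-5-methoxy-3-[2-(3-methoxyphenyl)ethyl]phenol (2,6-bis(p-hydroxybenzyl)-3,5′-dimethoxy-3-hydroxybibenzyl; achiral) | COc1cccc(CCc2c(Cc3ccc(O)cc3)c(O)cc(OC)c2Cc2ccc(O)cc2)c1 | target

**Totals**
Total step count: 11.
Longest linear sequence: 10 steps (1 → 23 through steps 1–4 and 6–11); step 5 is a one-step side branch.

**Three steps most likely to fail, with fallbacks**

Step 6, the double Negishi coupling, is the most exposed step because both C–Br bonds are flanked on two sides and the ring is electron-rich. The risks are stalling at 11 or 12 and protodebromination. The fallback sets out from 5 and comes back at 13 without bromination or palladium. Friedel–Crafts benzylation of 5 with chloride 9 (2.2 equiv) and ZnCl2 (20 mol %) in CH2Cl2/MeNO2 at 0 °C → rt first gives the mono-benzylated esters methyl 2-{3-(benzyloxy)-2-[4-(benzyloxy)benzyl]-5-methoxyphenyl}acetate F1 and methyl 2-{5-(benzyloxy)-2-[4-(benzyloxy)benzyl]-3-methoxyphenyl}acetate F2. Each is benzylated a second time at the remaining position next to the CH2CO2Me group to give 13. The minor isomer benzylated between the two alkoxy groups must be removed by chromatography.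

Step 7, the Claisen condensation, may be slow because the enolate 15 sits between two ortho benzyl groups and a methyl ester is only a moderate acceptor. The fallback sets out from 13 and comes back at 17. Enolate 15 (LiN(SiMe3)2, THF, −78 °C) is added to the far more electrophilic 3-methoxybenzaldehyde in an aldol addition. This gives methyl 2-{3-(benzyloxy)-2,6-bis[4-(benzyloxy)benzyl]-5-methoxyphenyl}-3-hydroxy-3-(3-methoxyphenyl)propanoate F3 as a racemic diastereomer mixture. Oxidation with Dess–Martin periodinane (CH2Cl2, rt) then gives the β-keto ester 17, and the route continues with step 8.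

Step 10, the acid-catalysed dehydration, could be accompanied by acid-induced benzyl ether cleavage or migration, or by capture of the benzylic cation by one of the electron-rich rings. The fallback sets out from 20 and comes back at 21 under basic conditions only. MsCl and Et3N in CH2Cl2 at 0 °C give 2-{3-(benzyloxy)-2,6-bis[4-(benzyloxy)benzyl]-5-methoxyphenyl}-1-(3-methoxyphenyl)ethyl methanesulfonate F4. E2 elimination with DBU in toluene at 80 °C then gives stilbene 21.

**Further compounds**
F1 | step 6 | methyl 2-{3-(benzyloxy)-2-[4-(benzyloxy)benzyl]-5-methoxyphenyl}acetate | COC(=O)Cc1cc(OC)cc(OCc2ccccc2)c1Cc1ccc(OCc2ccccc2)cc1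
F2 | step 6 | methyl 2-{5-(benzyloxy)-2-[4-(benzyloxy)benzyl]-3-methoxyphenyl}acetate | COC(=O)Cc1cc(OCc2ccccc2)cc(OC)c1Cc1ccc(OCc2ccccc2)cc1
F3 | step 7 | methyl 2-{3-(benzyloxy)-2,6-bis[4-(benzyloxy)benzyl]-5-methoxyphenyl}-3-hydroxy-3-(3-methoxyphenyl)propanoate (racemic diastereomer mixture) | COC(=O)C(C(O)c1cccc(OC)c1)c1c(Cc2ccc(OCc3ccccc3)cc2)c(OC)cc(OCc2ccccc2)c1Cc1ccc(OCc2ccccc2)cc1
F4 | step 10 | 2-{3-(benzyloxy)-2,6-bis[4-(benzyloxy)benzyl]-5-methoxyphenyl}-1-(3-methoxyphenyl)ethyl methanesulfonate (racemic) | COc1cccc(C(OS(C)(=O)=O)Cc2c(Cc3ccc(OCc4ccccc4)cc3)c(OCc3ccccc3)cc(OC)c2Cc2ccc(OCc3ccccc3)cc2)c1
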